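**Strategy.** The target is a C12-bridged bis-resorcinol whose only element of dissymmetry is the C5(ring A)–O–C1(ring B) ether. Without that bond the skeleton is a twofold-symmetric 1,12-bis(3,5-dioxyphenyl)dodecane: chain carbon C12' on ring A C3 and C1' on ring B C4 each sit meta to two ring oxygens (A: C1, C5; B: C2, C6). The key step forms both aryl–alkyl bonds at once: two 3,5-dimethoxybenzynes, released from two equivalents of 1-fluoro-3,5-dimethoxybenzene, each capture one end of 1,12-dilithiododecane at the former C–F carbon. The ether is then closed by mono-demethylation, iodination between the methoxy groups of the other ring and Ullmann macrocyclisation.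

Key step: step 3

Remark on the chemistry: the two rings of 8 are equivalent, so step 4 can differentiate them only statistically. Demethylation is placed before iodination because a hot thiolate would be expected to attack the ethers flanking an iodine first, and the C–I bond itself. Compound 3 is prepared and handled as an ethereal stock solution.

**Step 1**
Reactants: 1 1,12-dibromododecane
Product: 2 1,12-diiodododecane
Conditions: NaI (4 equiv), acetone, reflux
Reagents that add atoms: sodium iodide, [Na+].[I-]
Why: Finkelstein halide exchange (SN2) at two unhindered primary carbons, driven by precipitation of NaBr from acetone.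

**Step 2**
Reactants: 2 1,12-diiodododecane
Product: 3 1,12-dilithiododecane (pentane–Et2O solution under argon, titrated on an aliquot and used the same day)
Conditions: t-BuLi (4.2 equiv), pentane/Et2O 3:2, −78 °C; then rt, 1 h
Reagents that add atoms: tert-butyllithium, [Li]C(C)(C)C
Why: lithium–iodine exchange at a primary alkyl iodide is fast at −78 °C and is made irreversible by the second equivalent of t-BuLi per iodide, which destroys the tert-butyl iodide formed by elimination, while the twelve-carbon spacing rules out cyclisation.

**Step 3**
Reactants: 4 1-fluoro-3,5-dimethoxybenzene (two equivalents react); 3 1,12-dilithiododecane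
Product: 8 1,12-bis(3,5-dimethoxyphenyl)dodecane, via (2-fluoro-4,6-dimethoxyphenyl)lithium 5 (not isolated), via 3,5-dimethoxybenzyne 6 (not isolated), via 1,12-bis(2-lithio-3,5-dimethoxyphenyl)dodecane 7 (not isolated)
Conditions: 4 (2.3 equiv), s-BuLi (2.2 equiv), THF, −78 °C, 1 h; add 3 (1.0 equiv), −78 °C → rt; H2O
Reagents that add atoms: none
Why: s-BuLi removes the proton flanked by fluorine and a methoxy group of 4 at −78 °C (directed ortho-metalation at the most acidic site; 4 is symmetric, so both such sites are equivalent), and since the base is used slightly short of 4 none remains when 5 loses LiF on warming to give aryne 6. Each primary C–Li end of 3 then adds to the aryne carbon that carried fluorine, because this places the new carbanion of 7 next to the inductively withdrawing, lithium-coordinating methoxy group; water protonates that position, leaving the chain meta to both oxygens. The closest known reaction type is the addition of alkyllithium reagents to 3-alkoxyarynes generated from fluoroarenes, an established entry to 5-alkylresorcinol ethers, applied here at both ends of one dilithioalkane. No ring is closed and no stereocentre is formed. The step needs regioselective meta-attack, secured by the methoxy group beside the triple bond, and addition of the alkyl- rather than an aryllithium to the aryne, favoured by the higher nucleophilicity of the primary alkyllithium and by having 3 present before the aryne is released.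

**Step 4**
Reactants: 8 1,12-bis(3,5-dimethoxyphenyl)dodecane
Product: 9 3-[12-(3,5-dimethoxyphenyl)dodecyl]-5-methoxyphenol
Conditions: NaSEt (1.0 equiv), DMF, 140 °C; aq HCl
Reagents that add atoms: none
Why: thiolate SN2 cleavage of an aryl methyl ether stops at one methyl per ring because the phenoxide formed resists a second cleavage, and as the rings are equivalent one equivalent of thiolate should give a statistical mixture from which mono-phenol 9 is separated by polarity, with recovered 8 recycled and the over-cleaved diphenol re-methylated to 8.

**Step 5**
Reactants: 9 3-[12-(3,5-dimethoxyphenyl)dodecyl]-5-methoxyphenol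
Product: 11 3-[12-(4-iodo-3,5-dimethoxyphenyl)dodecyl]-5-methoxyphenol, via lithium 3-[12-(4-lithio-3,5-dimethoxyphenyl)dodecyl]-5-methoxyphenolate 10 (not isolated)
Conditions: n-BuLi (2.1 equiv), THF, 0 °C → rt; ICH2CH2I (1.3 equiv), −78 °C → rt; aq HCl
Reagents that add atoms: 1,2-diiodoethane, ICCI
Why: the first equivalent of n-BuLi forms the lithium phenolate, whose negative charge shields ring A from metalation, the second removes the proton between the two methoxy groups of ring B (directed ortho-metalation at the doubly activated site), and 1,2-diiodoethane iodinates the aryllithium with loss of ethylene without attacking the electron-rich phenolate ring as I2 would.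

**Step 6**
Reactants: 11 3-[12-(4-iodo-3,5-dimethoxyphenyl)dodecyl]-5-methoxyphenol
Product: 12 macrocyclic diaryl ether, the tri-O-methyl ether of the target: the phenol oxygen of ring A is bonded to C4 of the 3,5-dimethoxyphenyl ring B (between its two methoxy groups), the (CH2)12 chain joins the two rings, 20-membered ring
Conditions: CuI (1.0 equiv), picolinic acid (2.0 equiv), K3PO4 (3 equiv), DMSO, 100 °C, syringe-pump addition of 11 (final 2 mM)
Reagents that add atoms: none
Why: intramolecular Ullmann diaryl ether synthesis in which the phenolate of ring A and the aryl iodide of ring B are joined at monovalent copper (oxidative addition to a trivalent copper aryl, then reductive elimination), with a picolinate ligand suited to ortho-disubstituted partners and slow addition at high dilution favouring the 20-membered ring over oligomers.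

**Step 7**
Reactants: 12 macrocyclic tri-O-methyl ether
Product: 13 target macrocycle CNP0314249.0: ring A carries OH at C1, the chain at C3 and the ether oxygen at C5; ring B carries the ether oxygen at C1, OH at C2 and C6 and the chain at C4
Conditions: BBr3 (6 equiv), CH2Cl2, −78 °C → rt; H2O
Reagents that add atoms: none
Why: BBr3 cleaves all three aryl methyl ethers (bromide attacks the methyl group of each O–B complex), while the diaryl ether, which offers no carbon open to SN2 attack, stays intact.

**Compound list**
1 | 1,12-dibromododecane | BrCCCCCCCCCCCCBr | starting material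
2 | 1,12-diiodododecane | ICCCCCCCCCCCCI | intermediate
3 | 1,12-dilithiododecane | [Li]CCCCCCCCCCCC[Li] | intermediate
4 | 1-fluoro-3,5-dimethoxybenzene | COc1cc(F)cc(OC)c1 | starting material
5 | (2-fluoro-4,6-dimethoxyphenyl)lithium | [Li]c1c(F)cc(OC)cc1OC | intermediate
6 | 3,5-dimethoxybenzyne (1,2-didehydro-3,5-dimethoxybenzene) | COC1=CC(OC)=CC#C1 | intermediate
7 | 1,12-bis(2-lithio-3,5-dimethoxyphenyl)dodecane | [Li]c1c(CCCCCCCCCCCCc2cc(OC)cc(OC)c2[Li])cc(OC)cc1OC | intermediate
8 | 1,12-bis(3,5-dimethoxyphenyl)dodecane | COc1cc(CCCCCCCCCCCCc2cc(OC)cc(OC)c2)cc(OC)c1 | intermediate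
9 | 3-[12-(3,5-dimethoxyphenyl)dodecyl]-5-methoxyphenol | COc1cc(O)cc(CCCCCCCCCCCCc2cc(OC)cc(OC)c2)c1 | intermediate
10 | lithium 3-[12-(4-lithio-3,5-dimethoxyphenyl)dodecyl]-5-methoxyphenolate | [Li]Oc1cc(OC)cc(CCCCCCCCCCCCc2cc(OC)c([Li])c(OC)c2)c1 | intermediate
11 | 3-[12-(4-iodo-3,5-dimethoxyphenyl)dodecyl]-5-methoxyphenol | COc1cc(O)cc(CCCCCCCCCCCCc2cc(OC)c(I)c(OC)c2)c1 | intermediate
12 | macrocyclic tri-O-methyl ether of the target (ring A: 1-methoxy-3-alkyl-5-aryloxy; ring B: 1-aryloxy-2,6-dimethoxy-4-alkyl; C12 bridge) | COc1cc2cc(c1)Oc1c(OC)cc(cc1OC)CCCCCCCCCCCC2 | intermediate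
13 | CNP0314249.0, macrocyclic bis-resorcinol diaryl ether (ring A: 1-hydroxy-3-alkyl-5-aryloxy; ring B: 1-aryloxy-2,6-dihydroxy-4-alkyl; C12 bridge) | Oc1cc2cc(c1)Oc1c(O)cc(cc1O)CCCCCCCCCCCC2 | target

**Step count.** Total: 7 steps. Longest linear sequence: 7 steps (1 → 2 → 3 → 8 → 9 → 11 → 12 → 13); 4 enters at step 3.

**Steps most likely to fail**

Step 3 (key step). The aryne may be intercepted by the aryllithium species present (5 or 7) instead of by the alkyllithium, or only one chain end may be arylated if the dilithioalkane aggregates or precipitates. The fallback is a cross-coupling that sets out from 1 and returns at 8. Compound 1 is converted with magnesium turnings in THF into the bis-Grignard reagent dodecane-1,12-diylbis(magnesium bromide) F1. F1 is then coupled at both ends with commercial 1-bromo-3,5-dimethoxybenzene (2.2 equiv) under Kumada conditions (NiCl2(dppp) catalyst, THF, reflux) to give 8.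

Step 6. Intermolecular coupling may outrun ring closure, or the hindered ring B position may lose its iodine reductively before the C–O bond forms. The fallback replaces the aryl halide by an aryl boron partner; it sets out from 9 and returns at 12. Compound 9 is dilithiated as in step 5 to 10, which is quenched with B(OiPr)3 and hydrolysed with dilute acid to [4-[12-(3-hydroxy-5-methoxyphenyl)dodecyl]-2,6-dimethoxyphenyl]boronic acid F2. Chan–Lam–Evans cyclisation at divalent copper (Cu(OAc)2, pyridine, 4 Å molecular sieves, CH2Cl2, air, rt, slow addition) should then close the ether to 12.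

Step 5. Metalation may stay incomplete because the dianion aggregates, or metalation and iodination may spill onto the phenolate ring. The fallback masks the phenol; it sets out from 9 and returns at 11. Compound 9 is silylated (TIPSCl, imidazole, DMF) to [3-[12-(3,5-dimethoxyphenyl)dodecyl]-5-methoxyphenoxy]tri(propan-2-yl)silane F3, whose bulky, non-directing silyl ether leaves only the position between the two methoxy groups of ring B open to n-BuLi (THF, 0 °C). The resulting [3-[12-(4-lithio-3,5-dimethoxyphenyl)dodecyl]-5-methoxyphenoxy]tri(propan-2-yl)silane F4 is quenched with I2 to [3-[12-(4-iodo-3,5-dimethoxyphenyl)dodecyl]-5-methoxyphenoxy]tri(propan-2-yl)silane F5. Tetrabutylammonium fluoride in THF then frees the phenol to give 11.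

**Further compounds**
F1 | step 3 | dodecane-1,12-diylbis(magnesium bromide) | Br[Mg]CCCCCCCCCCCC[Mg]Br
F2 | step 6 | [4-[12-(3-hydroxy-5-methoxyphenyl)dodecyl]-2,6-dimethoxyphenyl]boronic acid | COc1cc(O)cc(CCCCCCCCCCCCc2cc(OC)c(B(O)O)c(OC)c2)c1
F3 | step 5 | [3-[12-(3,5-dimethoxyphenyl)dodecyl]-5-methoxyphenoxy]tri(propan-2-yl)silane | COc1cc(O[Si](C(C)C)(C(C)C)C(C)C)cc(CCCCCCCCCCCCc2cc(OC)cc(OC)c2)c1
F4 | step 5 | [3-[12-(4-lithio-3,5-dimethoxyphenyl)dodecyl]-5-methoxyphenoxy]tri(propan-2-yl)silane | COc1cc(O[Si](C(C)C)(C(C)C)C(C)C)cc(CCCCCCCCCCCCc2cc(OC)c([Li])c(OC)c2)c1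
F5 | step 5 | [3-[12-(4-iodo-3,5-dimethoxyphenyl)dodecyl]-5-methoxyphenoxy]tri(propan-2-yl)silane | COc1cc(O[Si](C(C)C)(C(C)C)C(C)C)cc(CCCCCCCCCCCCc2cc(OC)c(I)c(OC)c2)c1
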